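The alpha run, the smallest of the earlier charges, ended at 7.5% Z from 0.86 equiv of Q. I divided that end reading by the charge to get the figure I would watch in a repeat: the yield per equivalent, 8.72%, meaning end Z in percent of the E charged for each equivalent of Q fed over 20 min.

| flask | E | Q | remark | time |
|---|---|---|---|---|
| alpha | 0.068 M | 0.86 equiv (fed, over 20 min) | run made earlier |  |
| theta | 0.068 M | 1.6 equiv (fed, over 20 min) | run made earlier |  |
| zeta | 0.068 M | 2.1 equiv (fed, over 20 min) | run made earlier |  |
| dawn | 0.068 M | 1.00 equiv (fed, over 20 min) |  | 20 min |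
| dusk | 0.068 M | 2.00 equiv (fed, over 20 min) |  | 20 min |
| summer | 0.068 M | 2.50 equiv (fed, over 20 min) |  | 20 min |

| run | time / min | Z / % |
|---|---|---|
| alpha | 1.50 | 0.2 |
| alpha | 3.00 | 0 |
| alpha | 6.00 | 0.8 |
| alpha | 10.0 | 2.3 |
| alpha | 20.0 | 7.5 |
| theta | 4.00 | 0.8 |
| theta | 8.00 | 3.1 |
| theta | 12.0 | 6.5 |
| theta | 15.0 | 8.2 |
| theta | 20.0 | 12.3 |
| zeta | 4.00 | 0.9 |
| zeta | 8.00 | 3.5 |
| zeta | 12.0 | 7.6 |
| zeta | 15.0 | 11.1 |
| zeta | 20.0 | 15.5 |

(each reading ± 0.3 percentage points)



- amount of Z at the end, in percent of the E charged, for each flask in turn (dawn, dusk, summer)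

Theta gave 7.69% and zeta 7.38%, so the yield per equivalent was lower at the larger charge, falling by 1.1 percentage points for each added equivalent between alpha and zeta, although the alpha figure was the least sure, since the same scatter of 0.3 points is divided there by the smallest charge.

I bracketed the flasks with two versions I could solve in my head. In the first, every Z formed stays and [E] holds near its start, so Z grows pseudo-first-order in Q, the yield per equivalent keeps its alpha value, and summer ends at 21.8%. In the second, Q consumes Z as fast as E makes it, so [Z] stands on a plateau independent of the charge, and summer ends at zeta's 15.5%. I put the real flask between them, since from theta to zeta the charge grew by a factor of 1.31 and Z by a slightly smaller 1.26. Keeping the straight fall, I reckoned 8.57% for dawn, 15.0% for dusk and 17.4% for summer.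

The forecast, which read the bend as “Z being consumed by more Q”, gave 8.9%, 14.8% and 17.1%.

Dawn, dusk and summer gave 8.32%, 15.2% and 18.1%.

    Z ⇌ D (K = 2.10, k = 0.0270 /min)
    Q → L (k = 0.0230 /min)
    E + Q → Z + G (k = 0.200 /M/min)
    Q + Z → X + G (k = 0.140 /M/min)

The yield per equivalent was 8.32% in dawn, against 8.72% read from alpha, and 7.60% in dusk. Continuing the straight fall from those two flasks to the charge of summer gives 18.1%, and summer stood at 18.1%. Part of what dusk lacked came from the drawn-out feeding of Q: with the same charge given at once, dusk ended at 21.4% against 15.2%, a yield per equivalent of 10.7%.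

The readings come from a simulation for substances that don't exist.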